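Numbering: ring A = C1 (carries benzoyl), C2–O, C3 (carries the CH2 link), C4–O, C5 (carries both prenyls), C6–O. Ring B = C1' (carries the link), C2' (C(OH)CH3), C5' (isopropenyl).
Cuts, in order: the two C5–prenyl bonds; C1–C2 of ring A, which turns the carbocycle into a 4-hydroxy-2-pyrone (C2 lactone carbonyl, ring O on C6, C1 a phenacyl CH2); C1–C(=O)Ph; C3–CH2; C1'–C2' of ring B.
Enabling feature: the benzoyl carbonyl and ring A form one seven-carbon run, PhC(=O)–C1–C6(=O)–C5–C4(=O)–C3–C2(=O), oxygenated at every second carbon. This is a folded benzoyl triketide, so C2 is at the acid level and can be passed from a ring oxygen to the doubly activated C1.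
Forward: ring B is closed first by an aldol reaction of seco-limonene and is joined through its CHO carbon to C3 of a bought pyrone. The 6-methyl group is then benzoylated, the pyrone ring is exchanged for carbocyclic ring A, and C5 is prenylated twice.
Stereochemistry: C5' is the stereocentre of (S)-limonene. C1' and C2' are set against it in the aldol closure (CHO trans to isopropenyl, OH cis to CHO), and no later step makes or endangers a stereocentre.

Key step: step 7

Remark: enolised di- and tricarbonyl compounds are written as one tautomer of a mobile mixture. The epoxide of the first step is carried on as its cis/trans mixture, because both of its new stereocentres disappear in the next step.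

Step 1
Reactants: 1 (S)-limonene
Product: 2 (4S)-1-methyl-4-(prop-1-en-2-yl)-7-oxabicyclo[4.1.0]heptane (limonene 1,2-oxide; cis/trans mixture at the epoxide)
Conditions: 3-chloroperbenzoic acid (mCPBA, 1.0 equiv), CH2Cl2, 0 °C
Reagents that add atoms: mCPBA, O=C(OO)c1cccc(Cl)c1
Why: The Prilezhaev epoxidation is electrophilic, so one equivalent of peracid should take the electron-richer trisubstituted ring alkene and leave the 1,1-disubstituted isopropenyl group.

Step 2
Reactants: 2 limonene 1,2-oxide
Product: 4 (3S)-6-oxo-3-(prop-1-en-2-yl)heptanal, via trans-diol 3 (not isolated)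
Conditions: H5IO6 (1.2 equiv), THF/H2O, 0 °C to rt
Reagents that add atoms: water, O
Why: Periodic acid first promotes hydrolysis of the epoxide to diol 3 and then cleaves it (Malaprade glycol cleavage), sparing the isopropenyl group and the non-enolisable stereocentre.

Step 3
Reactants: 4 (3S)-6-oxo-3-(prop-1-en-2-yl)heptanal
Product: 5 (1R,2S,5S)-2-hydroxy-2-methyl-5-(prop-1-en-2-yl)cyclopentane-1-carbaldehyde
Conditions: (R)-proline (20 mol %), CH2Cl2, rt
Reagents that add atoms: none
Why: In this enamine-catalysed 5-enolexo intramolecular aldol addition the amine condenses only with the aldehyde, so the aldehyde α-carbon attacks the methyl ketone; C1' forms with the enamine arm trans to the isopropenyl group, C2' forms with OH cis to CHO through the acid-to-carbonyl hydrogen bond of the transition state, (R)-proline should reinforce this sense, it is also the thermodynamic one (epimerisable C1', hydrogen-bonded cis hydroxy aldehyde), and the unheated medium holds back dehydration.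

Step 4
Reactants: 5 hydroxy aldehyde
Product: 6 (1R,2S,5S)-2-methyl-5-(prop-1-en-2-yl)-2-(triethylsilyloxy)cyclopentane-1-carbaldehyde
Conditions: Et3SiOTf (1.3 equiv), 2,6-lutidine (2 equiv), CH2Cl2, −78 to −20 °C
Reagents that add atoms: triethylsilyl trifluoromethanesulfonate, CC[Si](CC)(CC)OS(=O)(=O)C(F)(F)F
Why: Silyl triflate with a hindered pyridine is the standard silylation of a tertiary aldol hydroxyl, and the ether blocks retro-aldol cleavage and dehydration in step 5, saves base in step 6 and adds bulk beside C3 for step 8.

Step 5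
Reactants: 6 silyloxy aldehyde; 7 triacetic acid lactone (4-hydroxy-6-methyl-2H-pyran-2-one)
Product: 9 4-hydroxy-6-methyl-3-{[(1R,2S,5S)-2-methyl-5-(prop-1-en-2-yl)-2-(triethylsilyloxy)cyclopentyl]methyl}-2H-pyran-2-one, via alkylidene pyrandione 8 (not isolated)
Conditions: diethyl 2,6-dimethyl-1,4-dihydropyridine-3,5-dicarboxylate (Hantzsch ester, 1.1 equiv), (S)-proline (20 mol %), EtOH, rt to 40 °C
Reagents that add atoms: none
Why: In this three-component reductive alkylation (Knoevenagel condensation, then Hantzsch ester transfer hydrogenation) C3 is the only nucleophilic carbon of the pyrone, the hydride donor intercepts 8 before a second pyrone can add, and C1' keeps its more stable trans arrangement.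

Step 6
Reactants: 9 3-alkyl-4-hydroxy-6-methylpyrone; 10 methyl benzoate
Product: 11 4-hydroxy-6-(2-oxo-2-phenylethyl)-3-{[(1R,2S,5S)-2-methyl-5-(prop-1-en-2-yl)-2-(triethylsilyloxy)cyclopentyl]methyl}-2H-pyran-2-one
Conditions: lithium diisopropylamide (3.2 equiv), THF, −78 to −20 °C; 10 (1.1 equiv), −78 to 0 °C; cold 1 M HCl
Reagents that add atoms: none
Why: The base removes the 4-OH proton and then a vinylogous 6-methyl proton, the dianion undergoes a crossed Claisen acylation with the non-enolisable ester at the exocyclic carbon, and the third equivalent takes up the acidic phenacyl proton so that only one benzoyl group enters.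

Step 7
Reactants: 11 3-alkyl-4-hydroxy-6-phenacyl-2-pyrone
Product: 13 phenyl(2,4,6-trihydroxy-3-{[(1R,2S,5S)-2-methyl-5-(prop-1-en-2-yl)-2-(triethylsilyloxy)cyclopentyl]methyl}phenyl)methanone, via magnesium-chelated triketo ester 12 (not isolated)
Conditions: Mg(OMe)2 (4 equiv), MeOH, reflux, argon; cold 1 M HCl
Reagents that add atoms: none
Why: Methoxide from Mg(OMe)2 adds to the lactone carbonyl C2 of 11 and breaks the C2–O1 bond, which unmasks the magnesium-chelated triketo ester 12; its most acidic carbon, C1 between the C6 and benzoyl carbonyls, then attacks the ester carbonyl, methoxide leaves, and the cyclohexanetrione tautomerises to arene 13. The closest known reaction type is the base-induced conversion of 6-(2-oxoalkyl)-4-hydroxy-2-pyrones into acylphloroglucinols, an intramolecular Claisen (Dieckmann-type) condensation of a 3,5,7-triketo ester. The one ring that closes, carbocyclic ring A, does so through the C1–C2 bond in a 6-exo-trig mode, the attacked C=O lying outside the new ring. No stereocentre is formed: the ester α-carbon C3 of 12 is a mobile centre that ends sp2, and C1', C2' and C5' are not adjacent to any acidic position. The step needs Claisen closure to win over aldol closure and over retro-Claisen loss of the benzoyl group; the aldol path would have the alkyl-bearing C3 attack the conjugated phenyl ketone and give a quaternary carbon that cannot aromatise, so it stays reversible, while chelation by Mg2+ folds the tricarbonyl array, activates the ester and keeps the benzoylacetyl unit as an enolate that methoxide does not attack. Aromatisation to the magnesium phenolate removes 13 from all equilibria.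

Step 8
Reactants: 13 3-alkyl-2,4,6-trihydroxybenzophenone; 14 prenyl bromide (2.2 equiv)
Product: 16 O-triethylsilyl hypercalin B (2-benzoyl-3,5-dihydroxy-6,6-bis(3-methylbut-2-en-1-yl)-4-{[(1R,2S,5S)-2-methyl-5-(prop-1-en-2-yl)-2-(triethylsilyloxy)cyclopentyl]methyl}cyclohexa-2,4-dien-1-one), via 5-prenyl benzophenone 15 (not isolated)
Conditions: KOH (3.5 equiv), degassed MeOH/H2O, argon, 0 °C to rt
Reagents that add atoms: none
Why: In this alkylative dearomatisation of an acylphloroglucinol polyanion (the reaction that gives lupulone-type gem-diprenyl triketones) the free C5 is prenylated first to 15, the second SN2 alkylation should again choose C5 because C3 carries the β-branched, silyloxy-flanked ring B arm, and the protic medium solvates the phenolate oxygens and so favours C- over O-alkylation.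

Step 9
Reactants: 16 O-triethylsilyl hypercalin B
Product: 17 hypercalin B
Conditions: HF·pyridine, pyridine, THF, 0 °C to rt
Reagents that add atoms: none
Why: Fluoride-driven Si–O cleavage in a pyridine-buffered medium should free the tertiary alcohol without the strong acid that could ionise it or cyclise the prenyl groups onto the enols, and C2' is untouched because its C–O bond is not broken.

Compound list
1 | (S)-limonene | C=C(C)[C@H]1CCC(C)=CC1 | starting material
2 | (4S)-limonene 1,2-oxide, cis/trans mixture | C=C(C)[C@H]1CCC2(C)OC2C1 | intermediate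
3 | (1R,2R,4S)-1-methyl-4-(prop-1-en-2-yl)cyclohexane-1,2-diol | C=C(C)[C@H]1CC[C@@](C)(O)[C@H](O)C1 | intermediate
4 | (3S)-6-oxo-3-(prop-1-en-2-yl)heptanal | C=C(C)[C@H](CC=O)CCC(C)=O | intermediate
5 | (1R,2S,5S)-2-hydroxy-2-methyl-5-(prop-1-en-2-yl)cyclopentane-1-carbaldehyde | C=C(C)[C@H]1CC[C@](C)(O)[C@@H]1C=O | intermediate
6 | (1R,2S,5S)-2-methyl-5-(prop-1-en-2-yl)-2-(triethylsilyloxy)cyclopentane-1-carbaldehyde | C=C(C)[C@H]1CC[C@](C)(O[Si](CC)(CC)CC)[C@@H]1C=O | intermediate
7 | triacetic acid lactone | CC1=CC(O)=CC(=O)O1 | starting material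
8 | 6-methyl-3-{[(1R,2S,5S)-2-methyl-5-(prop-1-en-2-yl)-2-(triethylsilyloxy)cyclopentyl]methylidene}-2H-pyran-2,4(3H)-dione | C=C(C)[C@H]1CC[C@](C)(O[Si](CC)(CC)CC)[C@@H]1C=C1C(=O)C=C(C)OC1=O | intermediate
9 | 4-hydroxy-6-methyl-3-(ring B-methyl)-2-pyrone, Et3Si ether at C2' | C=C(C)[C@H]1CC[C@](C)(O[Si](CC)(CC)CC)[C@@H]1CC1=C(O)C=C(C)OC1=O | intermediate
10 | methyl benzoate | COC(=O)c1ccccc1 | starting material
11 | 4-hydroxy-6-phenacyl-3-(ring B-methyl)-2-pyrone, Et3Si ether at C2' | C=C(C)[C@H]1CC[C@](C)(O[Si](CC)(CC)CC)[C@@H]1CC1=C(O)C=C(CC(=O)c2ccccc2)OC1=O | intermediate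
12 | methyl 3,5,7-trioxo-7-phenyl-2-(ring B-methyl)heptanoate, Et3Si ether at C2', epimeric at C2 of the chain, present as its magnesium chelate | C=C(C)[C@H]1CC[C@](C)(O[Si](CC)(CC)CC)[C@@H]1CC(C(=O)OC)C(=O)CC(=O)CC(=O)c1ccccc1 | intermediate
13 | 2,4,6-trihydroxy-3-(ring B-methyl)benzophenone, Et3Si ether at C2' | C=C(C)[C@H]1CC[C@](C)(O[Si](CC)(CC)CC)[C@@H]1Cc1c(O)cc(O)c(C(=O)c2ccccc2)c1O | intermediate
14 | prenyl bromide | CC(C)=CCBr | starting material
15 | 2,4,6-trihydroxy-3-prenyl-5-(ring B-methyl)benzophenone, Et3Si ether at C2' | C=C(C)[C@H]1CC[C@](C)(O[Si](CC)(CC)CC)[C@@H]1Cc1c(O)c(CC=C(C)C)c(O)c(C(=O)c2ccccc2)c1O | intermediate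
16 | O-triethylsilyl hypercalin B | C=C(C)[C@H]1CC[C@](C)(O[Si](CC)(CC)CC)[C@@H]1CC1=C(O)C(CC=C(C)C)(CC=C(C)C)C(=O)C(C(=O)c2ccccc2)=C1O | intermediate
17 | hypercalin B | C=C(C)[C@H]1CC[C@](C)(O)[C@@H]1CC1=C(O)C(CC=C(C)C)(CC=C(C)C)C(=O)C(C(=O)c2ccccc2)=C1O | target

Total step count: 9. Longest linear sequence: 9 steps (1 to 17). Compounds 7, 10 and 14 are bought and enter directly.

Steps most likely to fail

**Step 8.** The second alkylation may spread over C5, C3 and the phenolate oxygens, and a further alkylation at C3 may follow. C3 and C5 are electronically equivalent, so only sterics separate them. The fallback sets out from 13 and returns at 16.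
- One equivalent of prenyl bromide under the same base is used to stop at 15, which is isolated.
- The second prenyl group is then brought in by a Tsuji–Trost allylation: Pd(PPh3)4 as the zerovalent palladium catalyst, methyl 3-methylbut-2-en-1-yl carbonate, THF, rt.
- The phosphine-bearing π-prenyl complex of divalent palladium is a much larger electrophile than the bromide, so it should respond more strongly to the bulk around C3.
- O-prenylated material re-ionises under the catalyst and is fed back to the C-alkylated product.
- No compound outside the list is made (entry F0).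

**Step 7.** The hindered, anionic lactone may open too slowly. Methoxide may strip off the benzoyl group by retro-Claisen cleavage, or the open chain may simply re-lactonise on work-up. The fallback sets out from 11 and returns at 17.
- The silyl ether is removed first (HF·pyridine) to give the free hydroxy phenacyl pyrone F1. Its tertiary hydroxyl is cis to the link CH2 and can reach C2 through a six-membered ring.
- With a non-nucleophilic base (NaH, THF, reflux) the internal alkoxide, not methoxide, should open the pyrone by translactonisation to the cis-fused triketo δ-lactone F2, which is not isolated.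
- A lactone is a better acyl donor than a methyl ester, and no external alkoxide is present to attack the benzoyl group.
- The same C1–C2 Claisen closure expels the tertiary alkoxide and gives the free 3-alkyl-2,4,6-trihydroxybenzophenone F3.
- Double prenylation of F3 under the conditions of step 8, through the 5-prenyl benzophenone F4, leads directly to 17 and makes step 9 unnecessary.

**Step 3.** The aldol may dehydrate to the conjugated cyclopentene aldehyde, and facial selectivity at the ketone (C2') may be incomplete. The fallback sets out from 4 and returns at 5.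
- Pinnick oxidation (NaClO2, NaH2PO4, 2-methylbut-2-ene) gives the keto acid F5.
- A nucleophile-catalysed aldol lactonisation (4-toluenesulfonyl chloride, 4-pyrrolidinopyridine, iPr2NEt, CH2Cl2) closes the bicyclic β-lactone F6.
- The four-membered ring of F6 can only be cis-fused, which forces the oxygen at C2' and the carbonyl carbon at C1' to be cis.
- Allylic 1,3-strain in the acylammonium enolate places the new bond trans to the isopropenyl group.
- LiAlH4 reduction gives the diol F7.
- Oxidation of the primary alcohol alone (catalytic 2,2,6,6-tetramethylpiperidine-1-oxyl, PhI(OAc)2, CH2Cl2) gives 5.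

Further compounds
F0 | step 8 | none | none
F1 | step 7 | 4-hydroxy-3-{[(1R,2S,5S)-2-hydroxy-2-methyl-5-(prop-1-en-2-yl)cyclopentyl]methyl}-6-(2-oxo-2-phenylethyl)-2H-pyran-2-one | C=C(C)[C@H]1CC[C@](C)(O)[C@@H]1CC1=C(O)C=C(CC(=O)c2ccccc2)OC1=O
F2 | step 7 | (4aR,5S,7aS)-7a-methyl-3-(3,5-dioxo-5-phenylpentanoyl)-5-(prop-1-en-2-yl)hexahydrocyclopenta[b]pyran-2(3H)-one, epimeric at C3 | C=C(C)[C@H]1CC[C@]2(C)OC(=O)C(C(=O)CC(=O)CC(=O)c3ccccc3)C[C@H]12
F3 | step 7 | phenyl(2,4,6-trihydroxy-3-{[(1R,2S,5S)-2-hydroxy-2-methyl-5-(prop-1-en-2-yl)cyclopentyl]methyl}phenyl)methanone | C=C(C)[C@H]1CC[C@](C)(O)[C@@H]1Cc1c(O)cc(O)c(C(=O)c2ccccc2)c1O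
F4 | step 7 | phenyl[2,4,6-trihydroxy-3-(3-methylbut-2-en-1-yl)-5-{[(1R,2S,5S)-2-hydroxy-2-methyl-5-(prop-1-en-2-yl)cyclopentyl]methyl}phenyl]methanone | C=C(C)[C@H]1CC[C@](C)(O)[C@@H]1Cc1c(O)c(CC=C(C)C)c(O)c(C(=O)c2ccccc2)c1O
F5 | step 3 | (3S)-6-oxo-3-(prop-1-en-2-yl)heptanoic acid | C=C(C)[C@H](CC(=O)O)CCC(C)=O
F6 | step 3 | (1R,2S,5S)-5-methyl-2-(prop-1-en-2-yl)-6-oxabicyclo[3.2.0]heptan-7-one | C=C(C)[C@H]1CC[C@]2(C)OC(=O)[C@H]12
F7 | step 3 | (1S,2S,3S)-2-(hydroxymethyl)-1-methyl-3-(prop-1-en-2-yl)cyclopentan-1-ol | C=C(C)[C@H]1CC[C@](C)(O)[C@@H]1CO
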